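The chemist at this flask wants to know when to stop for intermediate, with three earlier runs to go on.

| setting | alder | cedar | larch | flask |
|---|---|---|---|---|
| starting material | 0.20 M (fed, over 50 min) | 0.45 M (fed, over 50 min) | 0.30 M (fed, over 50 min) | 0.30 M (fed, over 50 min) |
| protic impurity | 0.060 M | 0.060 M | 0.060 M | 0.0600 M |
| catalyst | 0.63 mM | 0.63 mM | 1.3 mM | 0.63 mM |
| remark | run made earlier | run made earlier | run made earlier |  |
| time |  |  |  | 30 h |

| run | time / h | intermediate / % | product / % |
|---|---|---|---|
| alder | 0.667 | 32 | 0 |
| alder | 2.50 | 83 | 10 |
| alder | 8.00 | 62 | 24 |
| alder | 30.0 | 19 | 73 |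
| cedar | 0.667 | 33 | 0 |
| cedar | 2.50 | 81 | 6 |
| cedar | 8.00 | 63 | 30 |
| cedar | 30.0 | 18 | 76 |
| larch | 0.667 | 31 | 0 |
| larch | 2.50 | 73 | 14 |
| larch | 8.00 | 43 | 51 |
| larch | 30.0 | 4 | 88 |

(standard deviation of a reading: 2 percentage points)

- a reading or a percentage of product counts all its forms, free or not
- percentages count the whole charge, also what has not yet gone in

* time, not beyond 30 h, at which the flask holds most intermediate
* the amount of intermediate, in percent of the starting material charged, at that time
* the first time at which intermediate reaches 24%, in the same percent

Between 8.00 h and 30.0 h, intermediate decays at 0.0538 h⁻¹ in alder and 0.0569 h⁻¹ in cedar. This looks pseudo-first-order, and we take the mean, 0.0554 h⁻¹, for the flask, which has the same catalyst. Larch, with twice the catalyst, decays at 0.108 h⁻¹, twice that mean. So we divide by catalyst and get 0.0879 mM⁻¹ h⁻¹, the clearing constant, the decay rate of intermediate per unit of catalyst.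

Intermediate plus product at the end of alder and cedar averages 93.0%, our reading of the share that reaches intermediate. Early in the feed, intermediate grows as the square of time, so the first readings give a rise constant of 1.31 h⁻¹, or 1.85 h⁻¹ once unreacted feed is counted. The same square law puts 24% in the flask at 0.573 h.

We reckon 51.0% of starting material standing in the flask at the end of the feed. The peak comes when making equals clearing. Setting the peak height equal to the share that reaches intermediate gives 2.37 h, and decay since the mean time of formation, 0.958 h, gives a height of 83.2%. That assumed height is the weak link, so we put this answer back. For the flask we commit to a peak at 2.43 h with 83.3%.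

The forecast gives 2.6 h, 81% and 0.56 h, holding that “the second step is first order in catalyst”. Our height stands 2.3 percentage points above its height, and our time stands 0.170 h before its time.

The flask peaks at 2.45 h with 81.0% and reaches the level at 0.579 h, so the forecast is right within its margins.

    catalyst + intermediate → catalyst + product (k = 1.44 M⁻¹ min⁻¹)
    starting material + protic impurity → quenched substrate (k = 0.0666 M⁻¹ min⁻¹)
    starting material → intermediate (k = 0.0282 min⁻¹)
    crystals ⇌ product, rate k4*(cs4 - [product]) while solid is left; crystals form when [product] > cs4 (solubility = 31.0 mM, k = 0.430 min⁻¹)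

For the flask, the top is broad: it holds 79.7% at 1.96 h and 80.0% at 3.06 h, against 81.0% at the peak. The clearing constant then gives 18.6% at 30.0 h, and the flask holds 18.6%. For the neighbour with 0.160 mM of catalyst, the same constant gives a decay of 0.0141 h⁻¹ and 61.8% at that time. That neighbour peaks at 87.2% and holds 60.6% of intermediate at 30.0 h.

The readings were generated by integration for substances that don't exist.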